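Labdane numbering is used throughout (ring A = C1–C5 and C10, ring B = C5–C10, side chain C11–C16, C17 on C8, C20 on C10; α/β as in normal labdanes, H‑5 α, CH3‑10 β, side chain on C9 β).

**Plan**

1. Retrosynthesis: the caffeate ester is cut at O–C15, then C11=C12 (Wittig, C12–C16 from a chiral-pool β‑methyl γ‑lactone), and the C7=C8 olefin is traced back to a C7 ketone.
2. The decalin is then cut at C8–C9 and C5–C10 together: in ring B these bonds are separated by the two carbons C9–C10 on one side and the four carbons C5–C8 on the other, and ring A (C1–C4) is a four-carbon tether from C5 to C10, so the bicycle is the retron of an intramolecular Diels–Alder reaction of an acyclic 1,7,9‑decatriene (C9=C10 enal, C5=C6–C7=C8 diene whose C7 silyloxy group stores the oxygen that later places the olefin).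
3. Forward: an α‑quaternary C7 aldehyde (C2–C5) → enone by HWE (C6–C8, C17) → alkene cleavage to the C2 aldehyde → vinylogous aldol (C1, C9–C11, C20) → silylation and ester-to-enal adjustment → cycloaddition closes rings A and B at once → side chain, C7=C8 olefin, caffeate.
4. Stereochemistry: C2 from the catalytic asymmetric vinylogous Mukaiyama aldol; C5, C9 and C10 from the cycloaddition (endo transition state, E dienophile, equatorial C2 silyloxy group on a chair tether); C13 from the lactone; the olefin position from anti elimination of an axial C7 alcohol; the E cinnamate from caffeic acid.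

Key step: step 8

Assumption: the (R,R) Lewis base of step 4 is taken to deliver the (5R) carbinol 7; if the sense of induction with this aldehyde is the opposite, the (S,S) Lewis base is used in its place.

**Route**

Step 1
Reactants: 1 2,2-dimethylpent-4-enal; 2 diethyl (2-oxobutyl)phosphonate
Product: 3 (4E)-6,6-dimethylnona-4,8-dien-3-one
Conditions: NaH, THF, 0 °C to rt
Reagents that add atoms: none
Why: Horner–Wadsworth–Emmons olefination of a non-enolisable α‑quaternary aldehyde with a β‑ketophosphonate anion should give the E enone, the quaternary centre reinforcing the usual E preference.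

Step 2
Reactants: 3 (4E)-6,6-dimethylnona-4,8-dien-3-one
Product: 4 (4E)-3,3-dimethyl-6-oxooct-4-enal
Conditions: OsO4 (2 mol %), NaIO4 (4 equiv), 2,6-lutidine, dioxane/H2O, rt
Reagents that add atoms: osmium tetroxide O=[Os](=O)(=O)=O (catalytic oxygen carrier); sodium periodate [Na+].[O-]I(=O)(=O)=O
Why: Lemieux–Johnson oxidation should attack the electron-rich monosubstituted alkene much faster than the electron-poor, neopentyl-flanked enone double bond, so only the terminal carbon is excised.

Step 3
Reactants: 5 methyl 3-methylbut-2-enoate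
Product: 6 (1Z)-tert-butyl[(1-methoxy-3-methylbuta-1,3-dien-1-yl)oxy]dimethylsilane
Conditions: LiN(i-Pr)2, THF/DMPU, −78 °C; tert-butylchlorodimethylsilane, −78 °C to rt
Reagents that add atoms: tert-butylchlorodimethylsilane CC(C)(C)[Si](C)(C)Cl
Why: γ‑deprotonation gives the extended lithium dienolate, which is O‑silylated to the silyl ketene acetal needed for the vinylogous Mukaiyama aldol; its geometry has no later consequence.

Step 4
Reactants: 4 (4E)-3,3-dimethyl-6-oxooct-4-enal; 6 (1Z)-tert-butyl[(1-methoxy-3-methylbuta-1,3-dien-1-yl)oxy]dimethylsilane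
Product: 7 methyl (2E,5R,8E)-5-hydroxy-3,7,7-trimethyl-10-oxododeca-2,8-dienoate
Conditions: SiCl4 (1.1 equiv), (R,R)-bisphosphoramide Lewis base [two N,N'-dimethyl-1,1'-binaphthyl-2,2'-diamine phosphoramide units joined by an N,N'-dimethylpentane-1,5-diamine linker] (5 mol %), i-Pr2NEt (10 mol %), CH2Cl2, −78 °C; aqueous KF/KH2PO4
Reagents that add atoms: none
Why: In this catalytic asymmetric vinylogous Mukaiyama aldol reaction the chiral phosphoramide-bound trichlorosilyl cation activates only the aldehyde, the dienolate attacks through its γ‑carbon to give the E trisubstituted enoate, and the catalyst fixes the aldehyde face and so the carbinol configuration (labdane C2).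

Step 5
Reactants: 7 methyl (2E,5R,8E)-5-hydroxy-3,7,7-trimethyl-10-oxododeca-2,8-dienoate
Product: 9 methyl (2E,5R,8E,10Z)-5,10-bis(tert-butyldimethylsilyloxy)-3,7,7-trimethyldodeca-2,8,10-trienoate, via mono-silyl ether enone 8 (not isolated)
Conditions: tert-butyldimethylsilyl trifluoromethanesulfonate (2.6 equiv), Et3N (4 equiv), CH2Cl2, −78 to 0 °C
Reagents that add atoms: tert-butyldimethylsilyl trifluoromethanesulfonate CC(C)(C)[Si](C)(C)OS(=O)(=O)C(F)(F)F
Why: Silyl triflate/amine soft enolisation silylates the alcohol first and then enolises the ethyl ketone on its only enolisable side (C8; C4 is quaternary) to the Z 2‑silyloxy diene, the ester being inert at this temperature.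

Step 6
Reactants: 9 methyl (2E,5R,8E,10Z)-5,10-bis(tert-butyldimethylsilyloxy)-3,7,7-trimethyldodeca-2,8,10-trienoate
Product: 10 (2E,5R,8E,10Z)-5,10-bis(tert-butyldimethylsilyloxy)-3,7,7-trimethyldodeca-2,8,10-trien-1-ol
Conditions: i-Bu2AlH (2.3 equiv), CH2Cl2, −78 °C; aqueous potassium sodium tartrate
Reagents that add atoms: none
Why: i-Bu2AlH should reduce the conjugated ester 1,2 to the allylic alcohol without touching the silyl ether, the silyl enol ether or the alkene geometry.

Step 7
Reactants: 10 (2E,5R,8E,10Z)-5,10-bis(tert-butyldimethylsilyloxy)-3,7,7-trimethyldodeca-2,8,10-trien-1-ol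
Product: 11 (2E,5R,8E,10Z)-5,10-bis(tert-butyldimethylsilyloxy)-3,7,7-trimethyldodeca-2,8,10-trienal
Conditions: MnO2 (excess), CH2Cl2, rt
Reagents that add atoms: none
Why: MnO2 oxidises only the allylic alcohol to the E enal under neutral conditions that the acid-labile silyloxy diene should tolerate.

Step 8
Reactants: 11 (2E,5R,8E,10Z)-5,10-bis(tert-butyldimethylsilyloxy)-3,7,7-trimethyldodeca-2,8,10-trienal
Product: 12 2α,7-bis(tert-butyldimethylsilyloxy)-12,13,14,15,16-pentanorlabd-6-en-11-al (trans-decalin, H‑5 α, CH3‑10 β, formyl on C9 β, C8 methyl β)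
Conditions: Me2AlCl (0.5 equiv), CH2Cl2 (0.01 M), −78 to −20 °C; Et3N, then aqueous NaHCO3
Reagents that add atoms: none
Why: Me2AlCl binds the formyl oxygen and the C9=C10 enal adds to the C5=C6–C7=C8 silyloxy diene in a concerted, asynchronous [4+2] cycloaddition in which the C5–C10 bond leads; the closest known reaction type is the Lewis-acid-promoted intramolecular Diels–Alder reaction of (2E,8E,10E)-3-methyltrienals to angularly methylated trans-octalins. Ring B is closed as the new cyclohexene by the cycloaddition itself, and ring A is closed in the fused mode by the four-carbon tether C1–C4 in a chair-like, six-membered arrangement (the tether is too short for the bridged mode). The trans ring fusion (H‑5 α, CH3‑10 β) should follow from the endo transition state, in which the aluminium-complexed formyl group and the C10 methyl lie under the diene; C9 follows from the E dienophile by suprafacial addition (formyl cis to CH3‑10); the C8 methyl (β, from the Z enol ether) is corrected in step 11. The absolute sense is relayed from C2, whose silyloxy group sits equatorial on the chair tether because the axial position would be syn-diaxial to the C10 methyl and to one C4 methyl. The step needs endo over exo selectivity, π‑facial selectivity and cycloaddition in preference to aldol-type attack of the silyl enol ether on the complexed aldehyde; these are served by Lewis acid complexation, by the C2/C4/C10 substitution of the tether, and by high dilution, low temperature and the bulky silyl enol ether, whose C7 oxygen is only a stored oxidation level.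

Step 9
Reactants: 13 (R)-4-methyldihydrofuran-2(3H)-one
Product: 14 methyl (R)-4-bromo-3-methylbutanoate
Conditions: HBr (gas), MeOH, 0 °C to rt
Reagents that add atoms: hydrogen bromide Br; methanol CO
Why: Acid-mediated opening of the γ‑lactone by bromide at the O–CH2 carbon (SN2 away from the stereocentre) with Fischer esterification should give the γ‑bromo ester with C13 untouched.

Step 10
Reactants: 14 methyl (R)-4-bromo-3-methylbutanoate
Product: 15 [(R)-4-methoxy-2-methyl-4-oxobutyl]triphenylphosphonium bromide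
Conditions: PPh3, MeCN, reflux
Reagents that add atoms: triphenylphosphine c1ccc(cc1)P(c1ccccc1)c1ccccc1
Why: SN2 quaternisation of triphenylphosphine by the primary bromide gives the Wittig salt.

Step 11
Reactants: 12 2α,7-bis(tert-butyldimethylsilyloxy)-12,13,14,15,16-pentanorlabd-6-en-11-al; 15 [(R)-4-methoxy-2-methyl-4-oxobutyl]triphenylphosphonium bromide
Product: 17 methyl (11Z,13R)-2α-(tert-butyldimethylsilyloxy)-7-oxolabd-11-en-15-oate (C8 methyl α, H‑8 β), via silyl enol ether alkene 16 (not isolated)
Conditions: 15 (1.5 equiv), KN(SiMe3)2 (1.45 equiv), THF, −78 to 0 °C; 12, −78 °C to rt; then NaOMe (cat.), MeOH, 40 °C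
Reagents that add atoms: none
Why: Wittig olefination of the hindered aldehyde (already equatorial, so not at risk of epimerisation) with the non-stabilised ylide joins C11 to C12 (Z alkene, geometry irrelevant), and methoxide-catalysed methanolysis of the silyl enol ether then unveils the C7 ketone and equilibrates C8 to the equatorial α methyl.

Step 12
Reactants: 17 methyl (11Z,13R)-2α-(tert-butyldimethylsilyloxy)-7-oxolabd-11-en-15-oate
Product: 18 methyl (13S)-2α-(tert-butyldimethylsilyloxy)-7-oxolabdan-15-oate (C8 methyl α)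
Conditions: H2 (1 atm), 5% Pt/C, EtOAc, rt
Reagents that add atoms: none
Why: Hydrogenation of the disubstituted alkene over platinum, chosen over palladium to avoid double-bond migration into the C13 stereocentre, should leave the hindered ketone and the ester untouched.

Step 13
Reactants: 18 methyl (13S)-2α-(tert-butyldimethylsilyloxy)-7-oxolabdan-15-oate
Product: 19 methyl (13S)-2α-(tert-butyldimethylsilyloxy)-7α-hydroxylabdan-15-oate (C8 methyl α)
Conditions: LiBH(s-Bu)3, THF, −78 °C; H2O
Reagents that add atoms: none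
Why: The bulky hydride should attack the cyclohexanone from the equatorial direction and give the axial 7α alcohol cis to the equatorial C8 methyl, as with 2‑methylcyclohexanone; the ester is inert at −78 °C.

Step 14
Reactants: 19 methyl (13S)-2α-(tert-butyldimethylsilyloxy)-7α-hydroxylabdan-15-oate
Product: 20 methyl (13S)-2α-(tert-butyldimethylsilyloxy)labd-7-en-15-oate
Conditions: POCl3, pyridine, 0 to 60 °C
Reagents that add atoms: none
Why: E2 dehydration through the axial dichlorophosphate, which has anti-periplanar axial hydrogens at C8 and C6, should remove the tertiary H‑8 because this gives the more substituted olefin and because H‑6β is shielded by the syn-axial methyls on C4 and C10.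

Step 15
Reactants: 20 methyl (13S)-2α-(tert-butyldimethylsilyloxy)labd-7-en-15-oate
Product: 21 (13S)-2α-(tert-butyldimethylsilyloxy)labd-7-en-15-ol
Conditions: LiAlH4, THF, 0 °C
Reagents that add atoms: none
Why: LiAlH4 reduces the ester to the primary C15 alcohol while the isolated trisubstituted alkene and the silyl ether are inert.

Step 16
Reactants: 22 caffeic acid, (E)-3-(3,4-dihydroxyphenyl)prop-2-enoic acid
Product: 24 (E)-3-[3,4-bis(tert-butyldimethylsilyloxy)phenyl]prop-2-enoic acid, via tris-silyl caffeate 23 (not isolated)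
Conditions: tert-butylchlorodimethylsilane (3.5 equiv), imidazole, DMF, rt; then AcOH/THF/H2O, rt
Reagents that add atoms: tert-butylchlorodimethylsilane CC(C)(C)[Si](C)(C)Cl
Why: Exhaustive silylation followed by selective hydrolysis of the labile silyl ester should leave the two aryl silyl ethers and the free acid.

Step 17
Reactants: 21 (13S)-2α-(tert-butyldimethylsilyloxy)labd-7-en-15-ol; 24 (E)-3-[3,4-bis(tert-butyldimethylsilyloxy)phenyl]prop-2-enoic acid
Product: 25 (13S)-2α-(tert-butyldimethylsilyloxy)labd-7-en-15-yl (E)-3-[3,4-bis(tert-butyldimethylsilyloxy)phenyl]prop-2-enoate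
Conditions: N,N'-dicyclohexylcarbodiimide, DMAP (cat.), CH2Cl2, 0 °C to rt
Reagents that add atoms: none
Why: Steglich esterification acylates the unhindered primary alcohol without isomerising the E cinnamate.

Step 18
Reactants: 25 (13S)-2α-(tert-butyldimethylsilyloxy)labd-7-en-15-yl (E)-3-[3,4-bis(tert-butyldimethylsilyloxy)phenyl]prop-2-enoate
Product: 26 (2S,5S,9S,10S,13S)-2α-hydroxylabd-7-en-15-yl (E)-3-(3,4-dihydroxyphenyl)prop-2-enoate (target)
Conditions: HF·pyridine, THF/pyridine, 0 °C to rt
Reagents that add atoms: none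
Why: Fluoride should cleave the two aryl silyl ethers and the secondary silyl ether in one operation under buffered, non-basic conditions that spare the ester, the catechol and the trisubstituted olefin.

**Compound list**

1 | 2,2-dimethylpent-4-enal | C=CCC(C)(C)C=O | starting material
2 | diethyl (2-oxobutyl)phosphonate | CCC(=O)CP(=O)(OCC)OCC | starting material
3 | (4E)-6,6-dimethylnona-4,8-dien-3-one | CCC(=O)/C=C/C(C)(C)CC=C | intermediate
4 | (4E)-3,3-dimethyl-6-oxooct-4-enal | O=CCC(C)(C)/C=C/C(=O)CC | intermediate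
5 | methyl 3-methylbut-2-enoate | COC(=O)C=C(C)C | starting material
6 | (1Z)-tert-butyl[(1-methoxy-3-methylbuta-1,3-dien-1-yl)oxy]dimethylsilane | C=C(C)/C=C(/OC)O[Si](C)(C)C(C)(C)C | intermediate
7 | methyl (2E,5R,8E)-5-hydroxy-3,7,7-trimethyl-10-oxododeca-2,8-dienoate | COC(=O)/C=C(\C)C[C@@H](O)CC(C)(C)/C=C/C(=O)CC | intermediate
8 | methyl (2E,5R,8E)-5-(tert-butyldimethylsilyloxy)-3,7,7-trimethyl-10-oxododeca-2,8-dienoate | COC(=O)/C=C(\C)C[C@@H](O[Si](C)(C)C(C)(C)C)CC(C)(C)/C=C/C(=O)CC | intermediate (not isolated)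
9 | methyl (2E,5R,8E,10Z)-5,10-bis(tert-butyldimethylsilyloxy)-3,7,7-trimethyldodeca-2,8,10-trienoate | COC(=O)/C=C(\C)C[C@@H](O[Si](C)(C)C(C)(C)C)CC(C)(C)/C=C/C(O[Si](C)(C)C(C)(C)C)=C/C | intermediate
10 | (2E,5R,8E,10Z)-5,10-bis(tert-butyldimethylsilyloxy)-3,7,7-trimethyldodeca-2,8,10-trien-1-ol | OC/C=C(\C)C[C@@H](O[Si](C)(C)C(C)(C)C)CC(C)(C)/C=C/C(O[Si](C)(C)C(C)(C)C)=C/C | intermediate
11 | (2E,5R,8E,10Z)-5,10-bis(tert-butyldimethylsilyloxy)-3,7,7-trimethyldodeca-2,8,10-trienal | O=C/C=C(\C)C[C@@H](O[Si](C)(C)C(C)(C)C)CC(C)(C)/C=C/C(O[Si](C)(C)C(C)(C)C)=C/C | intermediate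
12 | 2α,7-bis(tert-butyldimethylsilyloxy)-12,13,14,15,16-pentanorlabd-6-en-11-al (H‑5 α, CH3‑10 β, 9β‑formyl, C8 methyl β) | C[C@H]1C(O[Si](C)(C)C(C)(C)C)=C[C@H]2C(C)(C)C[C@H](O[Si](C)(C)C(C)(C)C)C[C@]2(C)[C@H]1C=O | intermediate
13 | (R)-4-methyldihydrofuran-2(3H)-one | O=C1C[C@@H](C)CO1 | starting material
14 | methyl (R)-4-bromo-3-methylbutanoate | COC(=O)C[C@@H](C)CBr | intermediate
15 | [(R)-4-methoxy-2-methyl-4-oxobutyl]triphenylphosphonium bromide | COC(=O)C[C@@H](C)C[P+](c1ccccc1)(c1ccccc1)c1ccccc1.[Br-] | intermediate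
16 | methyl (11Z,13R)-2α,7-bis(tert-butyldimethylsilyloxy)labda-6,11-dien-15-oate (C8 methyl β) | C[C@H]1C(O[Si](C)(C)C(C)(C)C)=C[C@H]2C(C)(C)C[C@H](O[Si](C)(C)C(C)(C)C)C[C@]2(C)[C@H]1/C=C\[C@H](C)CC(=O)OC | intermediate (not isolated)
17 | methyl (11Z,13R)-2α-(tert-butyldimethylsilyloxy)-7-oxolabd-11-en-15-oate (C8 methyl α) | C[C@@H]1C(=O)C[C@H]2C(C)(C)C[C@H](O[Si](C)(C)C(C)(C)C)C[C@]2(C)[C@H]1/C=C\[C@H](C)CC(=O)OC | intermediate
18 | methyl (13S)-2α-(tert-butyldimethylsilyloxy)-7-oxolabdan-15-oate (C8 methyl α) | C[C@@H]1C(=O)C[C@H]2C(C)(C)C[C@H](O[Si](C)(C)C(C)(C)C)C[C@]2(C)[C@H]1CC[C@H](C)CC(=O)OC | intermediate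
19 | methyl (13S)-2α-(tert-butyldimethylsilyloxy)-7α-hydroxylabdan-15-oate (C8 methyl α) | C[C@@H]1[C@H](O)C[C@H]2C(C)(C)C[C@H](O[Si](C)(C)C(C)(C)C)C[C@]2(C)[C@H]1CC[C@H](C)CC(=O)OC | intermediate
20 | methyl (13S)-2α-(tert-butyldimethylsilyloxy)labd-7-en-15-oate | CC1=CC[C@H]2C(C)(C)C[C@H](O[Si](C)(C)C(C)(C)C)C[C@]2(C)[C@H]1CC[C@H](C)CC(=O)OC | intermediate
21 | (13S)-2α-(tert-butyldimethylsilyloxy)labd-7-en-15-ol | CC1=CC[C@H]2C(C)(C)C[C@H](O[Si](C)(C)C(C)(C)C)C[C@]2(C)[C@H]1CC[C@H](C)CCO | intermediate
22 | caffeic acid, (E)-3-(3,4-dihydroxyphenyl)prop-2-enoic acid | OC(=O)/C=C/c1ccc(O)c(O)c1 | starting material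
23 | tert-butyldimethylsilyl (E)-3-[3,4-bis(tert-butyldimethylsilyloxy)phenyl]prop-2-enoate | CC(C)(C)[Si](C)(C)OC(=O)/C=C/c1ccc(O[Si](C)(C)C(C)(C)C)c(O[Si](C)(C)C(C)(C)C)c1 | intermediate (not isolated)
24 | (E)-3-[3,4-bis(tert-butyldimethylsilyloxy)phenyl]prop-2-enoic acid | OC(=O)/C=C/c1ccc(O[Si](C)(C)C(C)(C)C)c(O[Si](C)(C)C(C)(C)C)c1 | intermediate
25 | (13S)-2α-(tert-butyldimethylsilyloxy)labd-7-en-15-yl (E)-3-[3,4-bis(tert-butyldimethylsilyloxy)phenyl]prop-2-enoate | CC1=CC[C@H]2C(C)(C)C[C@H](O[Si](C)(C)C(C)(C)C)C[C@]2(C)[C@H]1CC[C@H](C)CCOC(=O)/C=C/c1ccc(O[Si](C)(C)C(C)(C)C)c(O[Si](C)(C)C(C)(C)C)c1 | intermediate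
26 | (2S,5S,9S,10S,13S)-2α-hydroxylabd-7-en-15-yl (E)-3-(3,4-dihydroxyphenyl)prop-2-enoate | CC1=CC[C@H]2C(C)(C)C[C@H](O)C[C@]2(C)[C@H]1CC[C@H](C)CCOC(=O)/C=C/c1ccc(O)c(O)c1 | target

**Step count**

Total steps: 18. Longest linear sequence: 14 steps (steps 1, 2, 4–8, 11–15, 17, 18).

**Steps most likely to fail**

Step 8. The Lewis acid may strip the silyl enol ether and trigger aldol-type oligomerisation at the complexed aldehyde, or endo/exo control may erode so that cis-fused material forms. The fallback sets out from 9 and returns at 12. The ester 9 is cyclised thermally without any Lewis acid (toluene, 180 °C, sealed tube, 2,6-di-tert-butyl-4-methylphenol as inhibitor), which should give methyl 2α,7-bis(tert-butyldimethylsilyloxy)-12,13,14,15,16-pentanorlabd-6-en-11-oate F1 through the same chair tether, with isomers separated at this stage. Reduction with i-Bu2AlH gives 2α,7-bis(tert-butyldimethylsilyloxy)-12,13,14,15,16-pentanorlabd-6-en-11-ol F2, and Swern oxidation returns to aldehyde 12.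

Step 14. Regiocontrol of the elimination may be lost (C6=C7 instead of C7=C8), or chloride may substitute at C7. The fallback sets out from ketone 18 and returns at 20. Tf2O and 2,6-di-tert-butyl-4-methylpyridine in CH2Cl2 should give the more substituted enol triflate, methyl (13S)-2α-(tert-butyldimethylsilyloxy)-7-(trifluoromethanesulfonyloxy)labd-7-en-15-oate F3. Reduction of the triflate with Pd(OAc)2, PPh3, Bu3N and HCO2H in DMF then gives 20 with the olefin fixed at C7=C8.

Step 4. With an enolisable aliphatic aldehyde the silicon-based catalysis may give low enantioselectivity, low conversion or α‑chlorination. The fallback sets out from 4 and returns at 8. A Ti(O-i-Pr)4/BINOL-catalysed vinylogous aldol of 4 with 1-methoxy-1,3-bis(trimethylsilyloxy)buta-1,3-diene (the BINOL enantiomer that gives the 5S carbinol, acidic work-up) should give methyl (5S,8E)-5-hydroxy-7,7-dimethyl-3,10-dioxododec-8-enoate F4. Silylation with tert-butylchlorodimethylsilane and imidazole gives methyl (5S,8E)-5-(tert-butyldimethylsilyloxy)-7,7-dimethyl-3,10-dioxododec-8-enoate F5. NaH followed by N-phenylbis(trifluoromethanesulfonimide) converts the β‑keto ester, through its chelated sodium enolate, into methyl (2Z,5S,8E)-5-(tert-butyldimethylsilyloxy)-7,7-dimethyl-10-oxo-3-(trifluoromethanesulfonyloxy)dodeca-2,8-dienoate F6. Methylation with trimethylboroxine, Pd(PPh3)4 and K2CO3 in dioxane, with retention of geometry, gives 8, which is carried through step 5 as before.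

Further compounds

F1 | step 8 | methyl 2α,7-bis(tert-butyldimethylsilyloxy)-12,13,14,15,16-pentanorlabd-6-en-11-oate (C8 methyl β) | C[C@H]1C(O[Si](C)(C)C(C)(C)C)=C[C@H]2C(C)(C)C[C@H](O[Si](C)(C)C(C)(C)C)C[C@]2(C)[C@H]1C(=O)OC
F2 | step 8 | 2α,7-bis(tert-butyldimethylsilyloxy)-12,13,14,15,16-pentanorlabd-6-en-11-ol (C8 methyl β) | C[C@H]1C(O[Si](C)(C)C(C)(C)C)=C[C@H]2C(C)(C)C[C@H](O[Si](C)(C)C(C)(C)C)C[C@]2(C)[C@H]1CO
F3 | step 14 | methyl (13S)-2α-(tert-butyldimethylsilyloxy)-7-(trifluoromethanesulfonyloxy)labd-7-en-15-oate | CC1=C(OS(=O)(=O)C(F)(F)F)C[C@H]2C(C)(C)C[C@H](O[Si](C)(C)C(C)(C)C)C[C@]2(C)[C@H]1CC[C@H](C)CC(=O)OC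
F4 | step 4 | methyl (5S,8E)-5-hydroxy-7,7-dimethyl-3,10-dioxododec-8-enoate | COC(=O)CC(=O)C[C@@H](O)CC(C)(C)/C=C/C(=O)CC
F5 | step 4 | methyl (5S,8E)-5-(tert-butyldimethylsilyloxy)-7,7-dimethyl-3,10-dioxododec-8-enoate | COC(=O)CC(=O)C[C@@H](O[Si](C)(C)C(C)(C)C)CC(C)(C)/C=C/C(=O)CC
F6 | step 4 | methyl (2Z,5S,8E)-5-(tert-butyldimethylsilyloxy)-7,7-dimethyl-10-oxo-3-(trifluoromethanesulfonyloxy)dodeca-2,8-dienoate | COC(=O)/C=C(\OS(=O)(=O)C(F)(F)F)C[C@@H](O[Si](C)(C)C(C)(C)C)CC(C)(C)/C=C/C(=O)CC
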